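**Plan**

Numbering: ring A = C1 (quaternary, Me), C2, C3, C4 (OH, i-Pr), C5 (fusion CH). Ring B = C1, C5, C6 (O-aroyl), C7 (OH), C8 (Me) and C9 (epoxide), C10. β is the face of the C1 methyl.
Cuts: the retrosynthesis removes the epoxide oxygen, the O6–acyl bond and the C7 oxygen. It then exchanges the fusion bond C1–C5 for a C1–C6 bond, which gives a cis-decalin. That decalin is cut at C4–i-Pr, C5=C6 (aldol) and C1–C2 (Michael).
Enabling feature: the bond shared by rings A and B joins quaternary C1 to a CH (C5) that lies between the carbinol C4 and the oxygenated C6. C1 can therefore reach C5 from C6 by a 1,2-shift that leaves a C6 ketone.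
Forward order: the ring of (R)-3-methylcyclohexanone is annulated to a six-six octalone. One semipinacol shift then converts both six-membered rings into ring A (five) and ring B (seven). Ring B is oxidised afterwards and the ester is attached.
Stereochemistry: C1 comes from the (R)-1-phenylethylamine imine and C4 from axial organocerium attack. The C5 and C6 oxygens come from 4-OH-directed osmylation, C5 from inversion in the shift, and C6 from hydride delivered by the 4-OH. C7 comes from axial hydride attack on a C7 enone. C8 and C9 come from epoxidation anti to the C1 methyl and the 7β-silyl ether. The C8 methyl centre of the starting ketone only biases conformers and is erased later.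

Key step: step 8

Remark: the same atom numbers are kept for the decalin intermediates, where C1 and C6 are the fusion carbons. Ketone 3 is used as the mixture of epimers at its α-carbon, because that centre is rebuilt in step 3.

**Step 1**
Reactants: 1 (R)-3-methylcyclohexanone
Product: 3 (2RS,5R)-2,5-dimethylcyclohexan-1-one, via lithium enolate 2 (not isolated)
Conditions: LiN(i-Pr)2, THF, −78 °C; MeI, −78 to 0 °C
Reagents that add atoms: methyl iodide, CI
Why: Kinetic enolate alkylation: the bulky amide removes a proton from the methylene remote from the ring methyl, MeI alkylates that carbon, the minor 2,3-dimethyl isomer is removed by chromatography, and the new centre needs no control because step 3 passes through its enamine.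

**Step 2**
Reactants: 3 (2RS,5R)-2,5-dimethylcyclohexan-1-one; 4 (R)-1-phenylethylamine
Product: 5 (5R)-2,5-dimethyl-N-[(1R)-1-phenylethyl]cyclohexan-1-imine
Conditions: cat. TsOH, toluene, reflux, Dean–Stark trap
Reagents that add atoms: none
Why: Acid-catalysed ketimine condensation driven by azeotropic removal of water; C8 is untouched and the α-centre stays mobile through imine–enamine tautomerism.

**Step 3**
Reactants: 5 imine; 6 methyl vinyl ketone
Product: 8 (2S,5R)-2,5-dimethyl-2-(3-oxobutyl)cyclohexan-1-one, via Michael adduct imine 7 (not isolated)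
Conditions: THF, 25 °C; then 10% aq AcOH, 25 °C
Reagents that add atoms: water, O
Why: d'Angelo asymmetric Michael addition: the imine reacts through its more substituted secondary enamine in a compact aza-ene-like transition state, the enone approaches the face turned away from the phenyl group, which for the (R)-amine builds the (S)-quaternary carbon C1 (auxiliary control outweighs the weak bias of the remote C8 methyl), and aqueous acid then hydrolyses the imine.

**Step 4**
Reactants: 8 diketone
Product: 10 (4aS,7R)-4a,7-dimethyl-4,4a,5,6,7,8-hexahydronaphthalen-2(3H)-one, via cis-ketol 9 (not isolated)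
Conditions: NaOMe, MeOH, 60 °C
Reagents that add atoms: none
Why: Intramolecular aldol condensation (second half of a Robinson annulation): the methyl ketone enolate adds 6-(enolendo)-exo-trig to the ring ketone and the cis-ketol loses water to the conjugated octalone without touching C1 or C8.

**Step 5**
Reactants: 10 octalone
Product: 11 (2R,4aS,7R)-4a,7-dimethyl-2-(propan-2-yl)-2,3,4,4a,5,6,7,8-octahydronaphthalen-2-ol (4β-OH; 4α-i-Pr; C5=C6)
Conditions: i-PrMgCl, CeCl3 (anhydrous), THF, −78 to 0 °C; aq NH4Cl
Reagents that add atoms: isopropylmagnesium chloride, CC(C)[Mg]Cl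
Why: Imamoto organocerium 1,2-addition: the weakly basic cerium reagent suppresses enolisation, reduction and conjugate addition, and it attacks the cyclohexenone carbonyl axially from the α face, opposite the angular methyl, so that C4 carries a β-hydroxyl and an α-isopropyl group.

**Step 6**
Reactants: 11 allylic alcohol
Product: 13 4α-isopropyl-1β,8β-dimethyl-cis-decalin-4β,5β,6β-triol, via osmate ester TMEDA complex 12 (not isolated)
Conditions: OsO4 (1.05 equiv), TMEDA, CH2Cl2, −78 °C to rt; then aq Na2SO3, THF, reflux
Reagents that add atoms: osmium tetroxide, O=[Os](=O)(=O)=O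
Why: Donohoe hydroxyl-directed dihydroxylation: the OsO4–TMEDA complex accepts a hydrogen bond from the 4β-hydroxyl and adds suprafacially to the β face of C5=C6, the α face being screened by the pseudoaxial isopropyl group, which gives the all-cis 4β,5β,6β-triol and thereby the cis-decalin.

**Step 7**
Reactants: 13 triol
Product: 14 cis-decalin-4β,5β,6β-triol 5-methanesulfonate
Conditions: MsCl, Et3N, CH2Cl2, −20 to 0 °C
Reagents that add atoms: methanesulfonyl chloride, CS(=O)(=O)Cl
Why: Chemoselective sulfonylation: only the secondary C5 hydroxyl reacts while the two tertiary hydroxyls stay free, and since both are cis to the new mesylate no epoxide can form under the basic conditions.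

**Step 8**
Reactants: 14 triol 5-methanesulfonate
Product: 16 trans-fused 4β-hydroxy-8β-methyl-5αH-daucan-6-one, via bis(diethylaluminium) alkoxide 15 (not isolated)
Conditions: Et3Al (4 equiv), CH2Cl2, −78 to 0 °C; aq potassium sodium tartrate
Reagents that add atoms: none
Why: Et3Al turns both tertiary hydroxyls into diethylaluminium alkoxides and complexes the sulfonate, and as the C5–O bond lengthens the antiperiplanar fusion bond C6–C1 moves over to C5 while the C6 alkoxide collapses to the ketone, a concerted semipinacol rearrangement whose closest known relatives are the shifts of decalin-1,2-diol monosulfonates to hydroazulenones. Ring A (five-membered) is closed by contraction of the cyclohexane C1–C2–C3–C4–C5–C6 and ring B (seven-membered) by one-carbon expansion of the cyclohexane C1–C6–C7–C8–C9–C10, both through the same suprafacial three-centre 1,2-shift, so that no exo or endo cyclisation mode is involved. C5 is the only new stereocentre and is set by inversion: C1 arrives anti to the β-mesylate, H5 stays on the α face, and C1 migrates with retention so that its methyl stays β, which makes the fusion trans. The alignment is secured by the chair–chair conformer of the cis-decalin that has the isopropyl group, the mesylate and the C8 methyl equatorial and the oxygens on C4 and C6 axial; both oxygens are cis to the leaving group, so neither can close an epoxide. The selectivity that is needed is migration of C6–C1 in preference to the equally aligned C4–C3, and it rests on the higher migratory aptitude of the fully substituted C1 over the methylene C3 and on relief of strain in the crowded C1–C6 bond. The low temperature and the non-basic medium keep the β-hydroxy ketone from retro-aldol cleavage and C5 from epimerising.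

**Step 9**
Reactants: 16 hydroxy ketone
Product: 17 4β,6-bis(trimethylsilyloxy)-8β-methyl-5αH-dauc-6-ene (C6=C7 silyl enol ether)
Conditions: TMSOTf (3 equiv), Et3N, CH2Cl2, 0 °C
Reagents that add atoms: trimethylsilyl triflate, C[Si](C)(C)OS(=O)(=O)C(F)(F)F
Why: Soft enolisation and O-silylation with a silyl triflate and an amine: the tertiary hydroxyl is capped, which blocks retro-aldol cleavage, and the ketone enolises towards the C7 methylene because C5–H is buried between two fully substituted carbons and is therefore not epimerised.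

**Step 10**
Reactants: 17 bis-silyl compound
Product: 19 4β-hydroxy-5αH-dauc-7-en-6-one, via 4-O-trimethylsilyl enone 18 (not isolated)
Conditions: Pd(OAc)2 (1.1 equiv), MeCN, 25 °C; then 1 M aq HCl, THF, 0 °C
Reagents that add atoms: none
Why: Saegusa–Ito dehydrogenation: divalent palladium binds C7 from the open α face, syn β-hydride elimination takes the α-oriented H8 and can give only the C7=C8 enone because C4 bears no hydrogen, and dilute acid then frees the tertiary hydroxyl.

**Step 11**
Reactants: 19 hydroxy enone
Product: 21 5αH-dauc-7-ene-4β,6α-diol, via alkoxydiacetoxyborohydride 20 (not isolated)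
Conditions: Me4NBH(OAc)3, MeCN–AcOH, −30 °C
Reagents that add atoms: none
Why: Evans–Saksena hydroxyl-directed reduction: the 4β-hydroxyl displaces an acetate on boron and the bound hydride reaches C6 from the β face through a six-membered transition state, giving the equatorial 6α-alcohol (1,3-anti to O4) by 1,2-reduction, whereas the unbound reagent does not reduce ketones.

**Step 12**
Reactants: 22 4-hydroxybenzoic acid
Product: 24 4-(tert-butyldimethylsilyloxy)benzoic acid, via bis-silyl derivative 23 (not isolated)
Conditions: TBSCl (2.3 equiv), imidazole, DMF, 25 °C; then AcOH–THF–H2O, 25 °C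
Reagents that add atoms: tert-butyldimethylsilyl chloride, CC(C)(C)[Si](C)(C)Cl
Why: Exhaustive silylation followed by selective hydrolysis: the silyl ester is far more labile than the aryl silyl ether, so mild aqueous acid returns the carboxylic acid with the phenol still masked.

**Step 13**
Reactants: 21 diol; 24 silylated acid
Product: 26 6α-[4-(tert-butyldimethylsilyloxy)benzoyloxy]-5αH-dauc-7-en-4β-ol, via O-acylisourea 25 (not isolated)
Conditions: DCC, DMAP (cat.), CH2Cl2, 0 to 25 °C
Reagents that add atoms: none
Why: Steglich esterification: the DMAP-activated acyl group is taken up by the only secondary hydroxyl, the hindered tertiary C4 hydroxyl being inert, and C6 keeps its configuration because its C–O bond is not broken.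

**Step 14**
Reactants: 26 allylic ester
Product: 28 6α-[4-(tert-butyldimethylsilyloxy)benzoyloxy]-4β-hydroxy-5αH-dauc-8-en-7-one, via 7α-hydroperoxide 27 (not isolated)
Conditions: O2, tetraphenylporphyrin (cat.), hν, CH2Cl2, 0 °C; then Ac2O, pyridine, 0 to 25 °C
Reagents that add atoms: oxygen, O=O
Why: Schenck ene reaction followed by Kornblum–DeLaMare-type dehydration: singlet oxygen approaches the α face, bonds to C7 and takes the pseudoaxial H9α on the more substituted side of the alkene (H6 lies on the β face and is deactivated by the ester), which moves the double bond to C8=C9, and Ac2O–pyridine dehydrates the secondary hydroperoxide to the conjugated C7 ketone, so the C7 configuration at this stage does not matter.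

**Step 15**
Reactants: 28 C7 enone
Product: 29 6α-[4-(tert-butyldimethylsilyloxy)benzoyloxy]-5αH-dauc-8-ene-4β,7β-diol
Conditions: NaBH4, CeCl3·7H2O, MeOH, −78 °C
Reagents that add atoms: none
Why: Luche 1,2-reduction: hydride adds axially from the α face, anti to the axial H6β and away from the β angular methyl, so the new hydroxyl is the equatorial 7β one, trans to the 6α-ester, and the cold, nearly neutral medium prevents acyl migration.

**Step 16**
Reactants: 29 allylic alcohol
Product: 30 7β-triethylsilyl ether of 29
Conditions: TESCl, imidazole, DMF, 0 °C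
Reagents that add atoms: triethylsilyl chloride, CC[Si](CC)(CC)Cl
Why: Silylation of the only unhindered hydroxyl: masking O7 removes its syn-directing hydrogen bond and adds bulk to the β face before the epoxidation, while the tertiary C4 hydroxyl does not react with the silyl chloride.

**Step 17**
Reactants: 30 silyl ether
Product: 31 8α,9α-epoxide of 30
Conditions: dimethyldioxirane, acetone–CH2Cl2, 0 °C
Reagents that add atoms: dimethyldioxirane, CC1(C)OO1
Why: Dioxirane epoxidation (concerted oxygen transfer): the only remaining alkene C8=C9 is attacked from the α face because the β face carries the axial C1 methyl and the 7β-silyl ether, which sets C8 and C9 together, and the neutral medium spares epoxide, ester and silyl ethers.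

**Step 18**
Reactants: 31 bis-silylated epoxide
Product: 32 CNP0290052.1, 8α,9α-epoxy-6α-(4-hydroxybenzoyloxy)-5αH-daucane-4β,7β-diol
Conditions: Bu4NF, AcOH (equimolar), THF, 0 °C
Reagents that add atoms: none
Why: Fluoride-induced desilylation buffered with acetic acid: both Si–O bonds are cleaved while the buffer keeps the 7β-oxygen from Payne rearrangement and acyl migration, and no stereocentre is touched.

**Compound list**

1 | (R)-3-methylcyclohexanone | C[C@@H]1CCCC(=O)C1 | starting material
2 | lithium (5R)-5-methylcyclohex-1-en-1-olate | C[C@@H]1CCC=C([O-])C1.[Li+] | intermediate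
3 | (2RS,5R)-2,5-dimethylcyclohexan-1-one | CC1CC[C@@H](C)CC1=O | intermediate
4 | (R)-1-phenylethylamine | C[C@H](c1ccccc1)N | starting material
5 | (5R)-2,5-dimethyl-N-[(1R)-1-phenylethyl]cyclohexan-1-imine | CC1CC[C@@H](C)CC1=N[C@H](C)c1ccccc1 | intermediate
6 | methyl vinyl ketone | C=CC(C)=O | starting material
7 | 4-[(1S,4R)-1,4-dimethyl-2-{[(1R)-1-phenylethyl]imino}cyclohexyl]butan-2-one | CC(=O)CC[C@]1(C)CC[C@@H](C)CC1=N[C@H](C)c1ccccc1 | intermediate
8 | (2S,5R)-2,5-dimethyl-2-(3-oxobutyl)cyclohexan-1-one | CC(=O)CC[C@]1(C)CC[C@@H](C)CC1=O | intermediate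
9 | cis-ketol, 6β-hydroxy-1β,8β-dimethyl-cis-decalin-4-one | O=C1CC[C@]2(C)CC[C@@H](C)C[C@]2(O)C1 | intermediate
10 | (4aS,7R)-4a,7-dimethyl-4,4a,5,6,7,8-hexahydronaphthalen-2(3H)-one | O=C1CC[C@]2(C)CC[C@@H](C)CC2=C1 | intermediate
11 | (2R,4aS,7R)-4a,7-dimethyl-2-(propan-2-yl)-2,3,4,4a,5,6,7,8-octahydronaphthalen-2-ol | CC(C)[C@]1(O)CC[C@]2(C)CC[C@@H](C)CC2=C1 | intermediate
12 | 5β,6β-osmate ester of 11, TMEDA complex | CC(C)[C@]1(O)CC[C@]2(C)CC[C@@H](C)C[C@@]23O[Os](=O)(=O)O[C@@H]13.CN(C)CCN(C)C | intermediate
13 | 4α-isopropyl-1β,8β-dimethyl-cis-decalin-4β,5β,6β-triol | CC(C)[C@]1(O)CC[C@]2(C)CC[C@@H](C)C[C@]2(O)[C@H]1O | intermediate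
14 | triol 13 5-methanesulfonate (5β-OMs) | CC(C)[C@]1(O)CC[C@]2(C)CC[C@@H](C)C[C@]2(O)[C@H]1OS(C)(=O)=O | intermediate
15 | 4,6-bis(diethylaluminium) alkoxide of 14 | CC(C)[C@]1(O[Al](CC)CC)CC[C@]2(C)CC[C@@H](C)C[C@]2(O[Al](CC)CC)[C@H]1OS(C)(=O)=O | intermediate
16 | trans-fused 4β-hydroxy-8β-methyl-5αH-daucan-6-one | CC(C)[C@]1(O)CC[C@]2(C)CC[C@@H](C)CC(=O)[C@H]21 | intermediate
17 | 4β,6-bis(trimethylsilyloxy)-8β-methyl-5αH-dauc-6-ene | CC(C)[C@]1(O[Si](C)(C)C)CC[C@]2(C)CC[C@@H](C)C=C(O[Si](C)(C)C)[C@H]21 | intermediate
18 | 4β-trimethylsilyloxy-5αH-dauc-7-en-6-one | CC(C)[C@]1(O[Si](C)(C)C)CC[C@]2(C)CCC(C)=CC(=O)[C@H]21 | intermediate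
19 | 4β-hydroxy-5αH-dauc-7-en-6-one | CC(C)[C@]1(O)CC[C@]2(C)CCC(C)=CC(=O)[C@H]21 | intermediate
20 | tetramethylammonium 4-O-diacetoxyborohydride of 19 | CC(C)[C@]1(O[BH-](OC(C)=O)OC(C)=O)CC[C@]2(C)CCC(C)=CC(=O)[C@H]21.C[N+](C)(C)C | intermediate
21 | 5αH-dauc-7-ene-4β,6α-diol | CC(C)[C@]1(O)CC[C@]2(C)CCC(C)=C[C@H](O)[C@H]21 | intermediate
22 | 4-hydroxybenzoic acid | O=C(O)c1ccc(O)cc1 | starting material
23 | tert-butyldimethylsilyl 4-(tert-butyldimethylsilyloxy)benzoate | CC(C)(C)[Si](C)(C)Oc1ccc(cc1)C(=O)O[Si](C)(C)C(C)(C)C | intermediate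
24 | 4-(tert-butyldimethylsilyloxy)benzoic acid | CC(C)(C)[Si](C)(C)Oc1ccc(cc1)C(=O)O | intermediate
25 | O-acylisourea from 24 and DCC | CC(C)(C)[Si](C)(C)Oc1ccc(cc1)C(=O)OC(=NC1CCCCC1)NC1CCCCC1 | intermediate
26 | 6α-[4-(tert-butyldimethylsilyloxy)benzoyloxy]-5αH-dauc-7-en-4β-ol | CC(C)[C@]1(O)CC[C@]2(C)CCC(C)=C[C@H](OC(=O)c3ccc(O[Si](C)(C)C(C)(C)C)cc3)[C@H]21 | intermediate
27 | 7α-hydroperoxy-dauc-8-ene derived from 26 | CC(C)[C@]1(O)CC[C@]2(C)CC=C(C)[C@H](OO)[C@H](OC(=O)c3ccc(O[Si](C)(C)C(C)(C)C)cc3)[C@H]21 | intermediate
28 | 6α-[4-(tert-butyldimethylsilyloxy)benzoyloxy]-4β-hydroxy-5αH-dauc-8-en-7-one | CC(C)[C@]1(O)CC[C@]2(C)CC=C(C)C(=O)[C@H](OC(=O)c3ccc(O[Si](C)(C)C(C)(C)C)cc3)[C@H]21 | intermediate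
29 | 6α-[4-(tert-butyldimethylsilyloxy)benzoyloxy]-5αH-dauc-8-ene-4β,7β-diol | CC(C)[C@]1(O)CC[C@]2(C)CC=C(C)[C@@H](O)[C@H](OC(=O)c3ccc(O[Si](C)(C)C(C)(C)C)cc3)[C@H]21 | intermediate
30 | 7β-triethylsilyl ether of 29 | CC(C)[C@]1(O)CC[C@]2(C)CC=C(C)[C@@H](O[Si](CC)(CC)CC)[C@H](OC(=O)c3ccc(O[Si](C)(C)C(C)(C)C)cc3)[C@H]21 | intermediate
31 | 8α,9α-epoxide of 30 | CC(C)[C@]1(O)CC[C@]2(C)C[C@@H]3O[C@]3(C)[C@@H](O[Si](CC)(CC)CC)[C@H](OC(=O)c3ccc(O[Si](C)(C)C(C)(C)C)cc3)[C@H]21 | intermediate
32 | CNP0290052.1, 8α,9α-epoxy-6α-(4-hydroxybenzoyloxy)-5αH-daucane-4β,7β-diol | CC(C)[C@]1(O)CC[C@]2(C)C[C@@H]3O[C@]3(C)[C@@H](O)[C@H](OC(=O)c3ccc(O)cc3)[C@H]21 | target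

**Step count**

Total step count: 18. Longest linear sequence: 17 (steps 1–11 and 13–18). Step 12 prepares the acid fragment.

**Steps most likely to fail**

**Step 8.**
- Risk: the C4 alkoxide may push instead of the C6 alkoxide. The C4–C3 bond, which is equally well aligned, would then migrate and contract the carbinol ring without expanding the other ring. Ionisation could also run ahead of migration.
- Fallback: it sets out from 14 and removes the competing donor.
- TMSOTf (1 equiv) and 2,6-lutidine in CH2Cl2 at −78 °C should silylate the more accessible C4 hydroxyl, because the C6 hydroxyl is flanked by quaternary C1. This gives the 4-O-trimethylsilyl mesylate F1.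
- Only O6 can then be metalated. Et3Al (or KOt-Bu in t-BuOH) triggers the same C6-to-C5 shift and gives the 4-O-trimethylsilyl ketone F2.
- TMSOTf and Et3N convert F2 into 17, where the route is rejoined.

**Step 6.**
- Risk: osmylation on the face that carries the angular methyl may be slow, and attack from the α face may compete. That would give poor facial selectivity.
- Fallback: it sets out from 11 and installs the two oxygens one at a time.
- VO(acac)2 with t-BuOOH, directed by the 4β-hydroxyl, gives the 5β,6β-epoxy alcohol F3.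
- Al(Oi-Pr)3 in hot toluene isomerises the epoxide. Only C7 offers a proton, so the product is the 4β,5β-diol with a C6=C7 double bond F4.
- A second VO(acac)2/t-BuOOH epoxidation, now directed by the 5β-hydroxyl, gives the 6β,7β-epoxy diol F5.
- LiEt3BH opens F5 at the secondary C7 and leaves the 6β-hydroxyl, which is triol 13.

**Step 14.**
- Risk: hydrogen abstraction from the C8 methyl group would place the new double bond exocyclic. Attack on the β face with abstraction of H6 is the other way site selectivity could erode.
- Fallback: it sets out from 18, which is then isolated instead of being hydrolysed, and reaches the C7 ketone by enolate chemistry.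
- KN(SiMe3)2 in THF at −78 °C removes a C9 proton to give the extended dienolate. 2-(Phenylsulfonyl)-3-phenyloxaziridine hydroxylates it at C7 with deconjugation to the 7-hydroxy-dauc-8-en-6-one F6. Either C7 epimer serves.
- Dess–Martin periodinane gives the 6,7-dione F7, and dilute HCl frees the tertiary hydroxyl to give the hydroxy dione F8.
- One equivalent of Me4NBH(OAc)3, directed by the 4β-hydroxyl, reduces only C6 to the 6α-hydroxy-7-ketone F9.
- Steglich esterification of F9 with 24 returns to 28.

**Further compounds**

F1 | step 8 | 4-O-trimethylsilyl ether of mesylate 14 | CC(C)[C@]1(O[Si](C)(C)C)CC[C@]2(C)CC[C@@H](C)C[C@]2(O)[C@H]1OS(C)(=O)=O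
F2 | step 8 | 4β-trimethylsilyloxy-8β-methyl-5αH-daucan-6-one | CC(C)[C@]1(O[Si](C)(C)C)CC[C@]2(C)CC[C@@H](C)CC(=O)[C@H]21
F3 | step 6 | 5β,6β-epoxide of allylic alcohol 11 | CC(C)[C@]1(O)CC[C@]2(C)CC[C@@H](C)C[C@@]23O[C@@H]13
F4 | step 6 | 4α-isopropyl-1β,8β-dimethyl-octal-6-ene-4β,5β-diol (C6=C7) | CC(C)[C@]1(O)CC[C@]2(C)CC[C@@H](C)C=C2[C@H]1O
F5 | step 6 | 6β,7β-epoxide of F4 | CC(C)[C@]1(O)CC[C@]2(C)CC[C@@H](C)[C@H]3O[C@@]23[C@H]1O
F6 | step 14 | 7-hydroxy-4β-trimethylsilyloxy-5αH-dauc-8-en-6-one (C7 epimers) | CC(C)[C@]1(O[Si](C)(C)C)CC[C@]2(C)CC=C(C)C(O)C(=O)[C@H]21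
F7 | step 14 | 4β-trimethylsilyloxy-5αH-dauc-8-ene-6,7-dione | CC(C)[C@]1(O[Si](C)(C)C)CC[C@]2(C)CC=C(C)C(=O)C(=O)[C@H]21
F8 | step 14 | 4β-hydroxy-5αH-dauc-8-ene-6,7-dione | CC(C)[C@]1(O)CC[C@]2(C)CC=C(C)C(=O)C(=O)[C@H]21
F9 | step 14 | 4β,6α-dihydroxy-5αH-dauc-8-en-7-one | CC(C)[C@]1(O)CC[C@]2(C)CC=C(C)C(=O)[C@H](O)[C@H]21
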